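At the 4.00 h reading of Wednesday's run, intermediate A stood at 39.9%, higher than at any later reading. The new flask looks nearly the same: the gas is held at 200 mM, but the starting material is charged at twice the concentration.

| flask | starting material | gas | remark | time |
|---|---|---|---|---|
| Wednesday's | 1.5 M | 200 mM (held) | run made earlier |  |
| flask | 3.0 M | 200 mM (held) |  | 6.0 d |

Wednesday's run (percent of the starting material charged)

| time / h | intermediate A / % | target / % |
|---|---|---|
| 4.00 | 39.9 | 3.8 |
| 10.0 | 15.7 | 12.8 |
| 20.0 | 7.4 | 16.8 |
| 30.0 | 6.1 | 17.8 |

(scatter of a reading: 1 percentage point)

- percentages count the starting material that a species holds: one side product counts as two
- at the start none of coupling partner is dissolved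
- reactions considered so far: starting material + coupling partner -> intermediate A; coupling partner + intermediate A <-> intermediate B; coupling partner + intermediate A <-> target; gas <-> coupling partner; starting material + target -> side product

- the best time, 6.0 d at the latest, for intermediate A
- the amount of intermediate A, in percent of the starting material charged, at that time

I followed one molecule of dissolved coupling partner. It meets either starting material or intermediate A, and the forward steps of both are first order in it:

rate of making A = k_make[starting material][coupling partner]

rate of using A = k_use[intermediate A][coupling partner]

peak, with the back runs set aside: k_make[starting material] = k_use[intermediate A]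

So [coupling partner] cancels at this fork, and k_make/k_use, a selectivity factor, is a ratio of constants. Doubling the charge scales both concentrations, so I took the supply of partner to move the time of the peak and not its height. Wednesday's highest reading, which need not stand at the peak itself, gives 39.9% for the peak share, the highest part of the charge standing as intermediate A, give or take 1 percentage point.

For the flask I reckoned 39.9% of the charge, or 1.20 M. I took two limits for its time: a constant [coupling partner] keeps it at Wednesday's highest reading, 4.00 h, and a fixed rate of supply stretches it with the charge to 8.00 h, so I expected it between the two.

The forecast said 43% at 0.27 d: “Doubling the charge should thus leave the peak percentage nearly unchanged”.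

The flask gave 39.5% at 0.267 d.

    starting material + coupling partner → intermediate A (k = 3.76 /M/h)
    coupling partner + intermediate A ⇌ intermediate B (K = 47.0 /M, k = 2.85 /M/h)
    coupling partner + intermediate A ⇌ target (K = 14.0 /M, k = 0.712 /M/h)
    gas ⇌ coupling partner, rate k4*(csat - [coupling partner]) (kL = 2.90 /h)
    starting material + target → side product (k = 0.268 /M/h)

The flask's peak of 39.5% stood within the scatter of 1 point around my reckoned 39.9%, and its time of 6.40 h fell inside my span. The same flask read at 40 h had also reached 39.5%. At 6.00 d, the forward path from intermediate A to intermediate B ran 4.0 times the forward path to target. The flask then held intermediate B at 61.9% against target at 18.4%.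

All runs stem from a simulated flask for an exercise; scatter was added.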